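If D stops falling while much of it still stands, suspect Q as the limiting reagent and ask what each reacted D costs in Q. In Sunday's run D reads 54.0% at 4.00 d and 54.7% at 5.00 d, and the other runs flatten likewise.

common to all: D 0.058 M

|  | Q | remark | time |
|---|---|---|---|
| Saturday's | 0.077 M | run made earlier |  |
| Thursday's | 0.081 M | run made earlier |  |
| Sunday's | 0.066 M | run made earlier |  |
| green | 0.0610 M |  | 10 d |
| violet | 0.0910 M |  | 10 d |

| run | time / d | D / % | J / % |
|---|---|---|---|
| Saturday's | 0.417 | 70.3 | 15.2 |
| Saturday's | 1.25 | 55.0 | 17.9 |
| Saturday's | 2.50 | 51.7 | 14.4 |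
| Saturday's | 4.00 | 50.0 | 13.6 |
| Saturday's | 5.00 | 51.5 | 12.7 |
| Thursday's | 1.04 | 55.9 | 15.6 |
| Thursday's | 2.08 | 50.9 | 13.6 |
| Thursday's | 3.00 | 47.3 | 13.1 |
| Thursday's | 4.00 | 48.0 | 13.3 |
| Thursday's | 5.00 | 47.3 | 12.4 |
| Sunday's | 0.417 | 74.3 | 13.3 |
| Sunday's | 1.25 | 60.4 | 16.5 |
| Sunday's | 2.50 | 56.4 | 14.6 |
| Sunday's | 4.00 | 54.0 | 14.2 |
| Sunday's | 5.00 | 54.7 | 12.1 |

(readings scatter by 1 percentage point)

* part of the D that has reacted at the end, green
* part of the D that has reacted at the end, violet
* what raising the concentration of Q from its lowest to its highest value here does to the part of the D that has reacted (changes below 5 percentage points count as none) (it falls / it rises / no change)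

- candidate steps: D + Q -> E + J; Q + E <-> G; Q + J -> L; J <-> Z

Call n, the Q cost, the Q charged over the D reacted at the last reading, with free Q taken as nil: 2.51 for Sunday's run, 2.74 for Saturday's and 2.65 for Thursday's. One point on a D reading moves Sunday's n by about 0.0555.

Now reckon the cost a second way, from the steps and the J readings. Each D reacted takes one Q, its E takes a second into G, and its J, unless still seen, takes a third into L. The count is therefore 3 minus J over D reacted. This gives 2.74 for Saturday's run, close to n there, but both figures lean on the same D reading, so that match is no check. For Sunday's run it gives 2.73, which is more than n by 0.220, a gap no single point explains. Here the count cheats: it books a Q on each E and each vanished J, yet G can return E and J can pass to Z, and neither costs Q.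

So hold to n, taken from the nearest run. My reckoning, which carries the last readings forward unchanged, gives 41.9% for green and 59.2% for violet.

The forecast says 43% (40% to 45.5%) for green and 58% (55% to 62%) for violet, so it rises, holding that “Q runs out rather than D”. Both of mine fall inside its ranges .

The flask gives 43.8% for green and 60.1% for violet, so it rises by 16 percentage points, as forecast. Green ends with 0.47% of its Q free against 56% of its D. Its n comes to 2.40, lower than Sunday's 2.51. Green's answer stands 1.7 points below the top of the forecast's range and 3.8 points above its bottom, so a green run reading beyond those margins would prove the forecast wrong.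

    D + Q → E + J (k = 1.70 × 10⁻⁴ L mol⁻¹ s⁻¹)
    Q + E ⇌ G, settled at all times (K = 12000 L mol⁻¹)
    Q + J → L (k = 6.50 × 10⁻⁴ L mol⁻¹ s⁻¹)
    J ⇌ Z (K = 1.40, k = 5.20 × 10⁻⁷ s⁻¹)

Take a flask like violet but with 0.055 M of Q: green's n gives 39.5% of D reacted, and the simulation gives 40.4%.

The readings were computed for substances that don't exist, and the scatter is random.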